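**Retrosynthetic overview**
1. Target 7 ⇐ aryl mesylate 6 (the ring-B OH is unmasked last) ⇐ phenol 5 by O-methylation.
2. 5 ⇐ mono-mesylate 2 by one substituent-programmed, one-pot triple C–H bromination (key step: all three C–Br bonds at once).
3. 2 ⇐ symmetric 2,2'-oxydiphenol 1 by desymmetrising mono-sulfonylation.
4. No diaryl-ether coupling (Ullmann, SNAr or Chan–Lam) is used: the C–O–C bond is bought in 1.
5. Ring order: both benzene rings are present in 1; no ring is formed in the route.

Assumption: the target has no stereocentre (it is achiral), so there is no enantiomer to control, and 2,2'-oxydiphenol (CAS 15764-52-0) is taken as a catalogue compound.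

**Step 1**
Reactants: 1 2,2'-oxydiphenol
Product: 2 2-(2-hydroxyphenoxy)phenyl methanesulfonate
Conditions: MsCl (0.8 equiv, slow addition), Et3N (1.0 equiv), CH2Cl2, −20 → 0 °C; unreacted 1 recycled
Reagents that add atoms: methanesulfonyl chloride, CS(=O)(=O)Cl
Why: Phenol O-sulfonylation (sulfene/Et3N) of a bis-phenol whose two OH groups are equivalent, so a sub-stoichiometric charge of MsCl gives mainly the mono-mesylate (about 48 % statistical, separable from 1 and the bis-mesylate) with no regiochemical question.

**Step 2**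
Reactants: 2 2-(2-hydroxyphenoxy)phenyl methanesulfonate
Product: 5 5-bromo-2-(3,5-dibromo-2-hydroxyphenoxy)phenyl methanesulfonate, via monobromide 3 (not isolated), via dibromide 4 (not isolated)
Conditions: Br2 (3.1 equiv), AcOH, 0 °C → rt, then 50 °C; aq. Na2S2O3
Reagents that add atoms: bromine, BrBr
Why: Electrophilic aromatic bromination steered by the two different oxygen groups: the free phenol ring takes bromine para and then ortho to OH (guaiacol pattern), and the third equivalent goes para to the ether oxygen on the other ring, because OMs is deactivating and the open positions of the dibromophenol ring are flanked and deactivated.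

**Step 3**
Reactants: 5 5-bromo-2-(3,5-dibromo-2-hydroxyphenoxy)phenyl methanesulfonate
Product: 6 5-bromo-2-(3,5-dibromo-2-methoxyphenoxy)phenyl methanesulfonate
Conditions: MeI (1.5 equiv), K2CO3 (2 equiv), DMF, rt
Reagents that add atoms: iodomethane, CI
Why: Williamson O-methylation of the only free OH, an acidic 2,6-disubstituted bromophenol (pKa about 7), while the non-migrating aryl mesylate, the aryl bromides and the diaryl ether are inert to K2CO3/MeI.

**Step 4**
Reactants: 6 5-bromo-2-(3,5-dibromo-2-methoxyphenoxy)phenyl methanesulfonate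
Product: 7 5-bromo-2-(3,5-dibromo-2-methoxyphenoxy)phenol
Conditions: KOH (5 equiv), 1,4-dioxane/H2O, 80 °C; then 1 M HCl
Reagents that add atoms: none
Why: Base hydrolysis of an aryl sulfonate (S–O cleavage by hydroxide or E1cB via sulfene) frees the phenol, while the methyl ether, the diaryl ether and the unactivated aryl bromides do not react with aqueous hydroxide at this temperature.

**Compound list**
1 | 2,2'-oxydiphenol | Oc1ccccc1Oc1ccccc1O | starting material
2 | 2-(2-hydroxyphenoxy)phenyl methanesulfonate | CS(=O)(=O)Oc1ccccc1Oc1ccccc1O | intermediate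
3 | 2-(5-bromo-2-hydroxyphenoxy)phenyl methanesulfonate (monobromide) | CS(=O)(=O)Oc1ccccc1Oc1cc(Br)ccc1O | intermediate
4 | 2-(3,5-dibromo-2-hydroxyphenoxy)phenyl methanesulfonate (dibromide) | CS(=O)(=O)Oc1ccccc1Oc1cc(Br)cc(Br)c1O | intermediate
5 | 5-bromo-2-(3,5-dibromo-2-hydroxyphenoxy)phenyl methanesulfonate | CS(=O)(=O)Oc1cc(Br)ccc1Oc1cc(Br)cc(Br)c1O | intermediate
6 | 5-bromo-2-(3,5-dibromo-2-methoxyphenoxy)phenyl methanesulfonate | COc1c(Br)cc(Br)cc1Oc1ccc(Br)cc1OS(C)(=O)=O | intermediate
7 | 5-bromo-2-(3,5-dibromo-2-methoxyphenoxy)phenol | COc1c(Br)cc(Br)cc1Oc1ccc(Br)cc1O | target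

**Total step count:** 4. **Longest linear sequence:** 4.

**Steps most likely to fail**

Step 2 (highest risk). The third bromine may not go cleanly para to the ether oxygen of the mesylate ring, or the reaction may under- or over-brominate. The fallback sets out from 2 and comes back at 6. Bromination is held at two equivalents (Br2 2.0 equiv, CH2Cl2, −20 °C), so only the phenol ring reacts, via 3, and dibromide 4 is now isolated. O-Methylation (MeI, K2CO3, DMF) gives 2-(3,5-dibromo-2-methoxyphenoxy)phenyl methanesulfonate F2. The last bromine is then introduced not by Br+ but through site-selective C–H thianthrenation (thianthrene S-oxide, TFAA, HBF4·OEt2, MeCN, 0 °C → rt). This reaction is para-selective to the strongest donor and does not tolerate flanked positions, so it gives 5-[4-(3,5-dibromo-2-methoxyphenoxy)-3-(methanesulfonyloxy)phenyl]thianthren-5-ium tetrafluoroborate F3. Photoredox/copper bromide transfer (LiBr, cat. Cu(MeCN)4BF4, cat. Ru(bpy)3(PF6)2, blue LED, MeCN) then gives 6.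

Step 1. Mono-mesylation is statistical and may give an awkward mixture of 1, 2 and bis-mesylate. The fallback sets out from 1 and comes back at 2. Exhaustive mesylation (MsCl 2.5 equiv, Et3N, CH2Cl2, 0 °C) gives oxydi-2,1-phenylene dimethanesulfonate F1 in one clean product. A single sulfonate is then removed with exactly 2.0 equiv KOH (dioxane/H2O, rt → 40 °C). The first cleavage consumes both equivalents of base and leaves a phenoxide whose charge slows a second attack, so the reaction stops at 2.

Step 4. Sulfonate hydrolysis may be sluggish or need conditions that are too harsh. The fallback sets out from 1 and comes back at 7, replacing the sulfonate mask by an ester that is cleaved by acyl–oxygen attack. Mono-pivaloylation (PivCl 0.8 equiv, Et3N, cat. DMAP, CH2Cl2, 0 °C) gives 2-(2-hydroxyphenoxy)phenyl pivalate F4. The same Br2/AcOH tribromination passes through 2-(5-bromo-2-hydroxyphenoxy)phenyl pivalate F5 and 2-(3,5-dibromo-2-hydroxyphenoxy)phenyl pivalate F6, neither isolated, to 5-bromo-2-(3,5-dibromo-2-hydroxyphenoxy)phenyl pivalate F7. Methylation (MeI, K2CO3, acetone, rt; the hindered pivaloyl group resists acyl transfer) gives 5-bromo-2-(3,5-dibromo-2-methoxyphenoxy)phenyl pivalate F8. LiOH in THF/H2O at rt then gives 7.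

**Further compounds**
F1 | step 1 | oxydi-2,1-phenylene dimethanesulfonate | CS(=O)(=O)Oc1ccccc1Oc1ccccc1OS(C)(=O)=O
F2 | step 2 | 2-(3,5-dibromo-2-methoxyphenoxy)phenyl methanesulfonate | COc1c(Br)cc(Br)cc1Oc1ccccc1OS(C)(=O)=O
F3 | step 2 | 5-[4-(3,5-dibromo-2-methoxyphenoxy)-3-(methanesulfonyloxy)phenyl]thianthren-5-ium tetrafluoroborate | COc1c(Br)cc(Br)cc1Oc1ccc(cc1OS(C)(=O)=O)[S+]1c2ccccc2Sc2ccccc12.F[B-](F)(F)F
F4 | step 4 | 2-(2-hydroxyphenoxy)phenyl pivalate | CC(C)(C)C(=O)Oc1ccccc1Oc1ccccc1O
F5 | step 4 | 2-(5-bromo-2-hydroxyphenoxy)phenyl pivalate | CC(C)(C)C(=O)Oc1ccccc1Oc1cc(Br)ccc1O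
F6 | step 4 | 2-(3,5-dibromo-2-hydroxyphenoxy)phenyl pivalate | CC(C)(C)C(=O)Oc1ccccc1Oc1cc(Br)cc(Br)c1O
F7 | step 4 | 5-bromo-2-(3,5-dibromo-2-hydroxyphenoxy)phenyl pivalate | CC(C)(C)C(=O)Oc1cc(Br)ccc1Oc1cc(Br)cc(Br)c1O
F8 | step 4 | 5-bromo-2-(3,5-dibromo-2-methoxyphenoxy)phenyl pivalate | COc1c(Br)cc(Br)cc1Oc1ccc(Br)cc1OC(=O)C(C)(C)C
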